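**Retrosynthetic overview**

1. Target 13 ⇐ primary-selective acetylation ⇐ Morita–Baylis–Hillman hydroxymethylation at C1 of epoxyquinol 11.
2. 11 ⇐ E1cB opening of the acetonide in epoxy ketone 9 (makes C1=C2, frees C3–OH) ⇐ hydroxyl-directed nucleophilic epoxidation of γ-hydroxy enone 8.
3. Key disconnection C4–C1': 8 ⇐ β-bromo enone 4, turned by Ni/Cr into a β-acylvinyl anion (a homoenolate equivalent at the enone oxidation level), plus (2E,6E)-farnesal 6; a chiral ligand on chromium sets C1'.
4. 4 ⇐ bromobenzene cis-dihydrodiol 1 (acetonide, diimide, allylic oxidation), which supplies the carbocycle and the C3 stereocentre that steers the oxirane; 6 ⇐ farnesol 5.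
5. Ring order: the carbocycle is present in 1; a temporary dioxolane is closed in step 1, the oxirane in step 6, and the dioxolane is cleaved in step 7.

**Assumptions and conventions**

- Assumption: (1S,2S)-3-bromocyclohexa-3,5-diene-1,2-diol (fermentation product of bromobenzene) and (2E,6E)-farnesol are taken as the commercial starting materials.
- Assumption: the (R)-configured ligand in step 5 is taken to give the (1'S) carbinol; if the sense of induction is the opposite, its enantiomer is used.
- Locants in the "Why" lines are those of the target ring: C1 carries CH2OAc, C2 is =CH, C3 is CHOH, C4 is the quaternary oxirane carbon, C5 is the oxirane CH, C6 is C=O, and C1' is the side-chain carbinol carbon.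

**Route**

Step 1
Reactants: 1 (1S,2S)-3-bromocyclohexa-3,5-diene-1,2-diol
Product: 2 (3aS,7aS)-4-bromo-2,2-dimethyl-3a,7a-dihydro-1,3-benzodioxole
Conditions: 2,2-dimethoxypropane, TsOH (cat.), acetone, 0 °C to rt; used at once
Reagents that add atoms: 2,2-dimethoxypropane, COC(C)(C)OC
Why: acid-catalysed acetonide formation (transketalisation) on the cis-diol, both stereocentres coming unchanged from 1.

Step 2
Reactants: 2 (3aS,7aS)-4-bromo-2,2-dimethyl-3a,7a-dihydro-1,3-benzodioxole
Product: 3 (3aS,7aS)-4-bromo-2,2-dimethyl-3a,6,7,7a-tetrahydro-1,3-benzodioxole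
Conditions: KO2CN=NCO2K, AcOH, MeOH, 0 °C to rt
Reagents that add atoms: none
Why: diimide reduction, a concerted syn transfer of H2 that takes the unhindered disubstituted alkene and leaves the bromine-bearing alkene and the C–Br bond alone, so no stereocentre is touched.

Step 3
Reactants: 3 (3aS,7aS)-4-bromo-2,2-dimethyl-3a,6,7,7a-tetrahydro-1,3-benzodioxole
Product: 4 (3aS,7aS)-7-bromo-2,2-dimethyl-3a,7a-dihydro-1,3-benzodioxol-5(4H)-one
Conditions: CrO3, 3,5-dimethylpyrazole, CH2Cl2, −20 °C
Reagents that add atoms: chromium trioxide, O=[Cr](=O)=O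
Why: allylic oxidation (Salmond conditions) at the only allylic methylene, next to the CH end of the vinyl bromide, gives the β-bromo enone, the other allylic C–H being a hindered acetal methine and no stereocentre being involved.

Step 4
Reactants: 5 (2E,6E)-farnesol
Product: 6 (2E,6E)-farnesal
Conditions: MnO2, CH2Cl2, rt
Reagents that add atoms: none
Why: chemoselective MnO2 oxidation of the primary allylic alcohol stops at the enal and keeps the 2E geometry.

Step 5
Reactants: 4 (3aS,7aS)-7-bromo-2,2-dimethyl-3a,7a-dihydro-1,3-benzodioxol-5(4H)-one; 6 (2E,6E)-farnesal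
Product: 8 (3aS,7aR)-7-[(1S,2E,6E)-1-hydroxy-3,7,11-trimethyldodeca-2,6,10-trien-1-yl]-2,2-dimethyl-3a,7a-dihydro-1,3-benzodioxol-5(4H)-one, via alkenylchromium dichloride 7 (not isolated)
Conditions: CrCl2 (4 equiv) pre-complexed 1:1:1 with Kishi-type (R)-4-isopropyl-2-(2-methanesulfonamidoaryl)oxazoline ligand and Et3N, NiCl2 (5 mol %), THF, rt; aq. sodium serinate work-up
Reagents that add atoms: none
Why: Nozaki–Hiyama–Kishi coupling, in which oxidative addition of zerovalent nickel into the activated C–Br bond and transmetalation to trivalent chromium turn the normally electrophilic β-carbon of the enone into a nucleophile (a β-acylvinyl anion) that adds 1,2 to the aldehyde carbon of 6 without touching the ketone, while the chiral sulfonamide ligand on chromium selects the aldehyde face so that the new carbinol C1' is S (reagent control).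

Step 6
Reactants: 8 (3aS,7aR)-7-[(1S,2E,6E)-1-hydroxy-3,7,11-trimethyldodeca-2,6,10-trien-1-yl]-2,2-dimethyl-3a,7a-dihydro-1,3-benzodioxol-5(4H)-one
Product: 9 (2R,3R,4S,5S)-2,3-epoxy-3-[(1S,2E,6E)-1-hydroxy-3,7,11-trimethyldodeca-2,6,10-trien-1-yl]-4,5-(isopropylidenedioxy)cyclohexan-1-one (oxirane trans to the dioxolane oxygens)
Conditions: t-BuOOH (2.4 equiv), n-BuLi (2.0 equiv), THF, −78 to −20 °C
Reagents that add atoms: tert-butyl hydroperoxide, CC(C)(C)OO
Why: hydroxyl-directed Weitz–Scheffer nucleophilic epoxidation, in which the lithium peroxide held by the C1' hydroxyl adds to C4 on the face anti to the dioxolane oxygen at C3 (in the A(1,2)-strain-minimised rotamer of the S carbinol the OH lies on that same face, so both controls agree) and the enolate closes the oxirane, setting C4 and C5 trans to the C3 oxygen while the isolated farnesyl alkenes stay inert to the peroxide anion.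

Step 7
Reactants: 9 (2R,3R,4S,5S)-2,3-epoxy-3-[(1S,2E,6E)-1-hydroxy-3,7,11-trimethyldodeca-2,6,10-trien-1-yl]-4,5-(isopropylidenedioxy)cyclohexan-1-one
Product: 11 (1R,5S,6S)-5-hydroxy-6-[(1S,2E,6E)-1-hydroxy-3,7,11-trimethyldodeca-2,6,10-trien-1-yl]-7-oxabicyclo[4.1.0]hept-3-en-2-one, via ring-opened hemiketal 10 (not isolated)
Conditions: DBU (1.05 equiv), CH2Cl2, −20 to 0 °C, then pH 7 buffer
Reagents that add atoms: none
Why: E1cB β-elimination (retro-oxa-Michael) of the β-alkoxy ketone, in which the C1 enolate expels the C2 oxygen of the dioxolane to form the C1=C2 enone and the resulting hemiketal loses acetone to free the C3 hydroxyl with its configuration untouched (the 6S label differs from the target's 6R only through CIP priorities, the geometry being the same).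

Step 8
Reactants: 11 (1R,5S,6S)-5-hydroxy-6-[(1S,2E,6E)-1-hydroxy-3,7,11-trimethyldodeca-2,6,10-trien-1-yl]-7-oxabicyclo[4.1.0]hept-3-en-2-one
Product: 12 (1R,5S,6R)-5-hydroxy-3-(hydroxymethyl)-6-[(1S,2E,6E)-1-hydroxy-3,7,11-trimethyldodeca-2,6,10-trien-1-yl]-7-oxabicyclo[4.1.0]hept-3-en-2-one
Conditions: aq. HCHO (37 %), DMAP (0.3 equiv), THF, rt
Reagents that add atoms: formaldehyde, C=O
Why: Morita–Baylis–Hillman reaction, in which DMAP adds to C2, the C1 enolate traps formaldehyde and DMAP is expelled, placing CH2OH on the enone α-carbon without touching any stereocentre.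

Step 9
Reactants: 12 (1R,5S,6R)-5-hydroxy-3-(hydroxymethyl)-6-[(1S,2E,6E)-1-hydroxy-3,7,11-trimethyldodeca-2,6,10-trien-1-yl]-7-oxabicyclo[4.1.0]hept-3-en-2-one
Product: 13 [(1R,5S,6R)-5-hydroxy-6-[(1S,2E,6E)-1-hydroxy-3,7,11-trimethyldodeca-2,6,10-trien-1-yl]-2-oxo-7-oxabicyclo[4.1.0]hept-3-en-3-yl]methyl acetate (CNP0137670.2)
Conditions: AcCl (1.05 equiv), 2,4,6-collidine, CH2Cl2, −78 °C
Reagents that add atoms: acetyl chloride, CC(Cl)=O
Why: kinetically selective O-acylation of the unhindered primary allylic hydroxyl over the two hindered secondary ones, no stereocentre being affected.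

**Compound list**

1 | (1S,2S)-3-bromocyclohexa-3,5-diene-1,2-diol | O[C@H]1C=CC=C(Br)[C@H]1O | starting material
2 | (3aS,7aS)-4-bromo-2,2-dimethyl-3a,7a-dihydro-1,3-benzodioxole | CC1(C)O[C@H]2C=CC=C(Br)[C@H]2O1 | intermediate
3 | (3aS,7aS)-4-bromo-2,2-dimethyl-3a,6,7,7a-tetrahydro-1,3-benzodioxole | CC1(C)O[C@H]2CCC=C(Br)[C@H]2O1 | intermediate
4 | (3aS,7aS)-7-bromo-2,2-dimethyl-3a,7a-dihydro-1,3-benzodioxol-5(4H)-one | CC1(C)O[C@H]2CC(=O)C=C(Br)[C@H]2O1 | intermediate
5 | (2E,6E)-farnesol, (2E,6E)-3,7,11-trimethyldodeca-2,6,10-trien-1-ol | OC/C=C(\C)CC/C=C(\C)CCC=C(C)C | starting material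
6 | (2E,6E)-farnesal, (2E,6E)-3,7,11-trimethyldodeca-2,6,10-trienal | O=C/C=C(\C)CC/C=C(\C)CCC=C(C)C | intermediate
7 | alkenylchromium dichloride from 4 (trivalent chromium on the former C–Br carbon; formed in the flask) | CC1(C)O[C@H]2CC(=O)C=C([Cr](Cl)Cl)[C@H]2O1 | intermediate
8 | (3aS,7aR)-7-[(1S,2E,6E)-1-hydroxy-3,7,11-trimethyldodeca-2,6,10-trien-1-yl]-2,2-dimethyl-3a,7a-dihydro-1,3-benzodioxol-5(4H)-one | CC1(C)O[C@H]2CC(=O)C=C([C@@H](O)/C=C(\C)CC/C=C(\C)CCC=C(C)C)[C@H]2O1 | intermediate
9 | (2R,3R,4S,5S)-2,3-epoxy-3-[(1S,2E,6E)-1-hydroxy-3,7,11-trimethyldodeca-2,6,10-trien-1-yl]-4,5-(isopropylidenedioxy)cyclohexan-1-one | C1[C@@H]3OC(C)(C)O[C@@H]3[C@@]2([C@@H](O)/C=C(\C)CC/C=C(\C)CCC=C(C)C)O[C@H]2C1=O | intermediate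
10 | ring-opened hemiketal: 11 carrying a 2-hydroxypropan-2-yl group on the C3 oxygen (formed in the flask) | C1=C[C@H](OC(C)(C)O)[C@@]2([C@@H](O)/C=C(\C)CC/C=C(\C)CCC=C(C)C)O[C@H]2C1=O | intermediate
11 | (1R,5S,6S)-5-hydroxy-6-[(1S,2E,6E)-1-hydroxy-3,7,11-trimethyldodeca-2,6,10-trien-1-yl]-7-oxabicyclo[4.1.0]hept-3-en-2-one | C1=C[C@H](O)[C@@]2([C@@H](O)/C=C(\C)CC/C=C(\C)CCC=C(C)C)O[C@H]2C1=O | intermediate
12 | (1R,5S,6R)-5-hydroxy-3-(hydroxymethyl)-6-[(1S,2E,6E)-1-hydroxy-3,7,11-trimethyldodeca-2,6,10-trien-1-yl]-7-oxabicyclo[4.1.0]hept-3-en-2-one | OCC1=C[C@H](O)[C@@]2([C@@H](O)/C=C(\C)CC/C=C(\C)CCC=C(C)C)O[C@H]2C1=O | intermediate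
13 | [(1R,5S,6R)-5-hydroxy-6-[(1S,2E,6E)-1-hydroxy-3,7,11-trimethyldodeca-2,6,10-trien-1-yl]-2-oxo-7-oxabicyclo[4.1.0]hept-3-en-3-yl]methyl acetate | CC(=O)OCC1=C[C@H](O)[C@@]2([C@@H](O)/C=C(\C)CC/C=C(\C)CCC=C(C)C)O[C@H]2C1=O | target

**Step count**

Total steps: 9. Longest linear sequence: 8 (steps 1, 2, 3, 5, 6, 7, 8, 9 from compound 1).

**Three steps most likely to fail, each with a fallback**

Step 5 (the coupling). Divalent chromium may simply reduce the bromo enone, any free amine may trigger loss of the acetonide and aromatisation, and the ligand may give poor control at C1'. The fallback sets out from 4 and comes back at 8. The ketone is masked (TMSOCH2CH2OTMS, cat. TMSOTf, CH2Cl2, −78 °C) as the bromo enone dioxolane F3. Bromine–lithium exchange (t-BuLi, 2 equiv, THF, −78 °C) gives the classical β-lithio enone ketal, which is added to 6 to give the carbinol dioxolane F4. The C1' epimers are separated by chromatography, since there is no reagent control here. Mild hydrolysis (PPTS, wet acetone) then gives 8.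

Step 6 (the epoxidation). Peroxide has to add to a fully substituted β-carbon, and the peroxide base can instead start the β-elimination of the acetonide in 8, which leads to aromatisation. The fallback sets out from 8 and comes back at 9, replacing delivery by the free hydroxyl with steric control on a protected substrate. Silylation (TESOTf, 2,6-lutidine, CH2Cl2, −78 °C) gives the triethylsilyl ether F5. Epoxidation under control of the dioxolane alone (t-BuOOH, Triton B, THF, 0 °C) gives the silylated epoxy ketone F6. HF·pyridine in THF then removes the silyl group to give 9.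

Step 3 (the allylic oxidation). Hexavalent chromium may attack the allylic acetal C–H or give a low yield. The fallback sets out from diene 2 and comes back at 4, so step 2 is skipped. NBS in wet THF adds HOBr across the distal alkene (bromonium anti to the dioxolane, water at the allylic carbon) to give the trans-bromohydrin F1. Bu3SnH with AIBN in benzene at 80 °C removes the secondary alkyl bromine but not the vinylic one, giving the allylic alcohol F2. MnO2 in CH2Cl2 then oxidises it to 4.

**Further compounds**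

F1 | step 3 | (3aR,4R,5S,7aS)-4,7-dibromo-2,2-dimethyl-3a,4,5,7a-tetrahydro-1,3-benzodioxol-5-ol (trans-bromohydrin; OH cis and alkyl Br trans to the dioxolane oxygens) | CC1(C)O[C@H]2[C@H](Br)[C@@H](O)C=C(Br)[C@H]2O1
F2 | step 3 | (3aS,5R,7aS)-7-bromo-2,2-dimethyl-3a,4,5,7a-tetrahydro-1,3-benzodioxol-5-ol (allylic alcohol) | CC1(C)O[C@H]2C[C@@H](O)C=C(Br)[C@H]2O1
F3 | step 5 | ethylene ketal (spiro-1,3-dioxolane at the former C=O) of 4, bromo enone dioxolane | CC1(C)O[C@H]2CC3(OCCO3)C=C(Br)[C@H]2O1
F4 | step 5 | ethylene ketal of 8, carbinol dioxolane with (1S) side-chain carbinol | CC1(C)O[C@H]2CC3(OCCO3)C=C([C@@H](O)/C=C(\C)CC/C=C(\C)CCC=C(C)C)[C@H]2O1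
F5 | step 6 | triethylsilyl ether of 8 at the C1' oxygen | CC1(C)O[C@H]2CC(=O)C=C([C@@H](O[Si](CC)(CC)CC)/C=C(\C)CC/C=C(\C)CCC=C(C)C)[C@H]2O1
F6 | step 6 | triethylsilyl ether of 9 at the C1' oxygen | C1[C@@H]3OC(C)(C)O[C@@H]3[C@@]2([C@@H](O[Si](CC)(CC)CC)/C=C(\C)CC/C=C(\C)CCC=C(C)C)O[C@H]2C1=O
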